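**Plan**
- Retrosynthesis cuts the C2–C3 bond of the 4-aryl-4-oxobutanoic acid: C2 becomes the α-carbon of an aldehyde, C3 the CH2 of an α-bromo aryl ketone. The enabling feature is the 1,4-dicarbonyl relation: the stereocentre is α to the carboxyl carbon and its bond partner is α to the aryl ketone.
- Before that, the acid is taken back to the aldehyde and the hydroquinone OH groups to acetates; the C13 dienal is cut between the geranyl CH2 and a three-carbon homoenolate unit.
- Forward: geranyl bromide + dioxolanylethyl Grignard gives the acetal and then the dienal; 2,5-dihydroxyacetophenone is acetylated and α-brominated.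
- The two halves are joined by an enantioselective photoredox/enamine α-alkylation, which forms the C–C bond and the only stereocentre together; Pinnick oxidation and deacetylation finish the route.
- Stereochemistry: the (S) centre is set by the chiral imidazolidinone catalyst (Re-face attack on the E-enamine); the E-alkene comes unchanged from geranyl bromide.

Key step: step 5

Assumption: the (2S,5R)-imidazolidinone is chosen on the usual model for this catalyst class (enamine turned away from tert-butyl, ring methyl covering the Si face); this sense of induction is recalled from the known reaction, not derived independently, and the mirror-image catalyst would be used if the sense proves opposite.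

**Step 1**
Reactants: 1 geranyl bromide ((2E)-1-bromo-3,7-dimethylocta-2,6-diene); 2 2-(2-bromoethyl)-1,3-dioxolane
Product: 4 2-[(4E)-5,9-dimethyldeca-4,8-dien-1-yl]-1,3-dioxolane, via [2-(1,3-dioxolan-2-yl)ethyl]magnesium bromide 3 (not isolated)
Conditions: 2, Mg turnings, THF, 20–25 °C; then 1, Li2CuCl4 (3 mol%), THF, −20 → 0 °C
Reagents that add atoms: none
Why: Copper-catalysed Grignard cross-coupling (Kochi type) of a primary allylic bromide should give the linear SN2 product with the E-alkene retained, the Grignard being kept below 30 °C to avoid its known decomposition.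

**Step 2**
Reactants: 4 2-[(4E)-5,9-dimethyldeca-4,8-dien-1-yl]-1,3-dioxolane
Product: 5 (5E)-6,10-dimethylundeca-5,9-dienal
Conditions: 1 M aq. HCl, THF, rt
Reagents that add atoms: water, O
Why: Acid-catalysed acetal hydrolysis under dilute aqueous conditions should free the aldehyde without protonating the trisubstituted alkenes.

**Step 3**
Reactants: 6 2,5-dihydroxyacetophenone
Product: 7 2-acetyl-1,4-phenylene diacetate
Conditions: Ac2O (2.5 equiv), pyridine, DMAP (cat.), CH2Cl2, 0 °C → rt
Reagents that add atoms: acetic anhydride, CC(=O)OC(C)=O
Why: DMAP-catalysed O-acylation should cap both phenols (including the hydrogen-bonded ortho one), which protects the hydroquinone from oxidation and deactivates the ring toward bromination.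

**Step 4**
Reactants: 7 2-acetyl-1,4-phenylene diacetate
Product: 8 2-(bromoacetyl)-1,4-phenylene diacetate
Conditions: CuBr2 (2.0 equiv), EtOAc/CHCl3 1:1, reflux
Reagents that add atoms: copper(II) bromide, Br[Cu]Br
Why: Copper(II) bromide α-bromination of an aryl methyl ketone (King–Ostrum conditions) should stop at the monobromide, and the acetoxy groups keep the ring from being brominated.

**Step 5**
Reactants: 5 (5E)-6,10-dimethylundeca-5,9-dienal (2 equiv); 8 2-(bromoacetyl)-1,4-phenylene diacetate
Product: 10 2-[(3S,6E)-3-formyl-7,11-dimethyldodeca-6,10-dienoyl]-1,4-phenylene diacetate, via catalyst-bound (E)-enamine 9 (not isolated)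
Conditions: (2S,5R)-2-tert-butyl-3,5-dimethylimidazolidin-4-one·TfOH (20 mol%), Ru(bpy)3Cl2 (0.5 mol%), 2,6-lutidine (2 equiv), degassed DMF, blue LED or fluorescent lamp, 23 °C
Reagents that add atoms: none
Why: Ru(I), formed by reductive quenching of photoexcited Ru(bpy)3(2+), should reduce bromide 8 by single-electron transfer to bromide ion and an electrophilic α-keto radical, which adds to the α-carbon of enamine 9; the resulting α-amino radical is oxidised to the iminium ion, whose hydrolysis releases aldehyde 10 and the catalyst. The closest known reaction type is the enantioselective photoredox organocatalytic α-alkylation of aldehydes with α-bromo carbonyl compounds, phenacyl bromides included. No ring is closed. The new C2 stereocentre is controlled by the catalyst: the tert-butyl group turns the E-enamine away from itself and the ring methyl covers the Si face, so the radical should enter from the Re face and give (S). The step needs the radical to choose the enamine over the two trisubstituted alkenes, and the α-amino radical to be oxidised before it can close 5-exo onto the C5=C6 alkene; the high nucleophilicity of the enamine and the fast, strongly exergonic electron transfer from the α-amino radical to 8 or to the excited photocatalyst should secure both. The hindered secondary amine and weakly basic 2,6-lutidine should leave the aryl acetates and the new, epimerisable α-centre untouched.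

**Step 6**
Reactants: 10 2-[(3S,6E)-3-formyl-7,11-dimethyldodeca-6,10-dienoyl]-1,4-phenylene diacetate
Product: 11 (2S,5E)-2-[2-(2,5-diacetoxyphenyl)-2-oxoethyl]-6,10-dimethylundeca-5,9-dienoic acid
Conditions: NaClO2, NaH2PO4, 2-methyl-2-butene (large excess), t-BuOH/H2O, 0 °C → rt, directly after isolation of 10
Reagents that add atoms: sodium chlorite, [Na+].[O-]Cl=O
Why: Pinnick oxidation at about pH 4 should convert the aldehyde into the acid without epimerising the α-centre, the excess 2-methyl-2-butene trapping hypochlorous acid before it reaches the chain alkenes.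

**Step 7**
Reactants: 11 (2S,5E)-2-[2-(2,5-diacetoxyphenyl)-2-oxoethyl]-6,10-dimethylundeca-5,9-dienoic acid
Product: 12 (2S,5E)-2-[2-(2,5-dihydroxyphenyl)-2-oxoethyl]-6,10-dimethylundeca-5,9-dienoic acid (target)
Conditions: K2CO3 (3 equiv), degassed MeOH, Ar, 0 °C → rt; work-up with dilute acid containing Na2S2O4
Reagents that add atoms: none
Why: Base-mediated transesterification (Zemplén-type methanolysis) of the two aryl acetates should free the hydroquinone; the stereocentre sits α to a carboxylate and is not enolised, and exclusion of air with a dithionite work-up guards against quinone formation.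

**Compound list**
1 | geranyl bromide, (2E)-1-bromo-3,7-dimethylocta-2,6-diene | CC(C)=CCC/C(C)=C/CBr | starting material
2 | 2-(2-bromoethyl)-1,3-dioxolane | BrCCC1OCCO1 | starting material
3 | [2-(1,3-dioxolan-2-yl)ethyl]magnesium bromide | Br[Mg]CCC1OCCO1 | intermediate (not isolated)
4 | 2-[(4E)-5,9-dimethyldeca-4,8-dien-1-yl]-1,3-dioxolane | CC(C)=CCC/C(C)=C/CCCC1OCCO1 | intermediate
5 | (5E)-6,10-dimethylundeca-5,9-dienal | CC(C)=CCC/C(C)=C/CCCC=O | intermediate
6 | 2,5-dihydroxyacetophenone | CC(=O)c1cc(O)ccc1O | starting material
7 | 2-acetyl-1,4-phenylene diacetate | CC(=O)Oc1ccc(OC(C)=O)c(C(C)=O)c1 | intermediate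
8 | 2-(bromoacetyl)-1,4-phenylene diacetate | CC(=O)Oc1ccc(OC(C)=O)c(C(=O)CBr)c1 | intermediate
9 | (E)-enamine of 5 with the (2S,5R)-2-tert-butyl-3,5-dimethylimidazolidin-4-one catalyst (N1-alkenyl) | CC(C)=CCC/C(C)=C/CCC/C=C/N1[C@H](C)C(=O)N(C)[C@H]1C(C)(C)C | intermediate (not isolated)
10 | 2-[(3S,6E)-3-formyl-7,11-dimethyldodeca-6,10-dienoyl]-1,4-phenylene diacetate | CC(C)=CCC/C(C)=C/CC[C@@H](CC(=O)c1cc(OC(C)=O)ccc1OC(C)=O)C=O | intermediate
11 | (2S,5E)-2-[2-(2,5-diacetoxyphenyl)-2-oxoethyl]-6,10-dimethylundeca-5,9-dienoic acid | CC(C)=CCC/C(C)=C/CC[C@@H](CC(=O)c1cc(OC(C)=O)ccc1OC(C)=O)C(=O)O | intermediate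
12 | (2S,5E)-2-[2-(2,5-dihydroxyphenyl)-2-oxoethyl]-6,10-dimethylundeca-5,9-dienoic acid | CC(C)=CCC/C(C)=C/CC[C@@H](CC(=O)c1cc(O)ccc1O)C(=O)O | target

**Step count**
Total steps: 7. Longest linear sequence: 5 (steps 1, 2, 5, 6, 7; the arene branch 3, 4, 5, 6, 7 is equally long).

**Steps most likely to fail**

Step 5. What may go wrong: poor facial selectivity on the enamine, addition of the α-keto radical to the chain alkenes, or 5-exo cyclisation of the α-amino radical before it is oxidised. Fallback by auxiliary-controlled ionic alkylation, setting out from 5 and 8 and returning at 12: aldehyde 5 is oxidised (NaClO2, NaH2PO4, 2-methyl-2-butene) to (5E)-6,10-dimethylundeca-5,9-dienoic acid F1. F1 is activated as the mixed pivalic anhydride (PivCl, Et3N, THF, −20 °C) and treated with lithiated (R)-4-benzyl-2-oxazolidinone to give (R)-4-benzyl-3-[(5E)-6,10-dimethylundeca-5,9-dienoyl]oxazolidin-2-one F2. The chelated Z-sodium enolate of F2 (NaHMDS, THF, −78 °C) is alkylated with bromide 8 on the face opposite the benzyl group, which should give the (S)-configured alkylated imide F3. LiOH/H2O2 (THF/H2O, 0 °C, argon, prompt Na2SO3 quench) should then remove the auxiliary and both aryl acetates in one operation and deliver 12.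

Step 1. What may go wrong: SN2′ attack giving the branched linalyl-type isomer, or thermal decomposition of the acetal Grignard reagent. Fallback through a sulfone-stabilised carbanion, setting out from 1 and 2 and returning at 4: bromide 1 and sodium benzenesulfinate (DMF, rt) give geranyl phenyl sulfone F4. Its α-lithio derivative (n-BuLi, THF/DMPU, −78 °C) is alkylated with 2 to give the racemic α-alkylated sulfone F5. Palladium-catalysed hydride desulfonylation (PdCl2(dppp), LiBHEt3, THF, 0 °C) should give acetal 4 with the alkene position and geometry retained.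

Step 4. What may go wrong: over-bromination to the dibromo ketone, or loss of the aryl acetates through the hydrogen bromide set free. Fallback by brominating a preformed enol ether, setting out from 7 and returning at 8: soft enolisation of 7 (TMSOTf, Et3N, CH2Cl2, 0 °C) gives the trimethylsilyl enol ether F6, which with NBS (THF, −78 → 0 °C) should give 8 under non-acidic conditions and strictly as the monobromide.

**Further compounds**
F1 | step 5 | (5E)-6,10-dimethylundeca-5,9-dienoic acid | CC(C)=CCC/C(C)=C/CCCC(=O)O
F2 | step 5 | (R)-4-benzyl-3-[(5E)-6,10-dimethylundeca-5,9-dienoyl]oxazolidin-2-one | CC(C)=CCC/C(C)=C/CCCC(=O)N1[C@H](Cc2ccccc2)COC1=O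
F3 | step 5 | (R)-4-benzyl-3-[(2S,5E)-2-[2-(2,5-diacetoxyphenyl)-2-oxoethyl]-6,10-dimethylundeca-5,9-dienoyl]oxazolidin-2-one | CC(C)=CCC/C(C)=C/CC[C@@H](CC(=O)c1cc(OC(C)=O)ccc1OC(C)=O)C(=O)N1[C@H](Cc2ccccc2)COC1=O
F4 | step 1 | geranyl phenyl sulfone, [(2E)-3,7-dimethylocta-2,6-dien-1-yl]sulfonylbenzene | CC(C)=CCC/C(C)=C/CS(=O)(=O)c1ccccc1
F5 | step 1 | 2-[(4E)-5,9-dimethyl-3-(phenylsulfonyl)deca-4,8-dien-1-yl]-1,3-dioxolane (racemic) | CC(C)=CCC/C(C)=C/C(CCC1OCCO1)S(=O)(=O)c1ccccc1
F6 | step 4 | 2-[1-(trimethylsilyloxy)ethenyl]-1,4-phenylene diacetate | C=C(O[Si](C)(C)C)c1cc(OC(C)=O)ccc1OC(C)=O
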